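**Strategy.** The side-chain-bearing quinone ring (C1, C2, C3, C4, C4a, C8a) is made last, by thermal ring expansion of a four-membered ring. A symmetric 3,6-bis(methoxymethoxy)benzocyclobutenedione carries C1, C4, C4a and C8a. Mono-addition of the dilithiated (R)-propargylic alcohol gives a 2-alkynyl-2-hydroxybenzocyclobutenone. Heating opens it to a ketene that closes onto the alkyne, so C2 (bearing the finished C1′ stereocentre) and C3 are inserted between the two former carbonyl carbons; the 1,4-quinone forms directly and the carbinol hydrogen ends as C3–H. The step exploits the para C1/C4 carbonyls flanking a monosubstituted C2=C3 unit on a symmetric 5,8-dioxygenated benzo ring. Esterification and MOM removal follow.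

Key step: step 7

Assumption: 1,2-diethoxy-1,2-bis(trimethylsilyloxy)ethene (3) is taken as a purchasable reagent; C1–C8a number the naphthoquinone core and C1′ is the carbinol carbon of the side chain.

Step 1
Reactants: 1 2-bromobenzene-1,4-diol
Product: 2 2-bromo-1,4-bis(methoxymethoxy)benzene
Conditions: MOMCl (2.5 equiv), i-Pr2NEt, CH2Cl2, 0 °C to rt
Reagents that add atoms: chloromethyl methyl ether (MOMCl), COCCl
Why: Double O-alkylation of the hydroquinone with MOMCl under amine base (Williamson-type acetal ether formation) should be clean, and MOM ethers tolerate lithium amides, organolithiums and heat yet leave later under mild Lewis acid.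

Step 2
Reactants: 2 2-bromo-1,4-bis(methoxymethoxy)benzene; 3 1,2-diethoxy-1,2-bis(trimethylsilyloxy)ethene (E/Z mixture)
Product: 6 3,6-bis(methoxymethoxy)benzocyclobutene-1,2-dione, via 3,6-bis(methoxymethoxy)benzyne 4 (not isolated), via bis-silyl ketal cycloadduct 5 (not isolated)
Conditions: LiTMP (from TMPH, n-BuLi; 1.3 equiv), 3 (2.5 equiv), THF, −78 °C to rt; then 1 M HCl, THF, 0 °C
Reagents that add atoms: none
Why: LiTMP should remove H-3 (flanked by Br and OMOM), loss of LiBr gives the symmetric aryne 4, and its known [2+2] cycloaddition with an electron-rich ketene silyl acetal followed by mild acid cleavage of the two silyl ethyl ketals gives the dione; because the aryne is symmetric and both ketal carbons become C=O, the E/Z and cis/trans mixtures converge.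

Step 3
Reactants: 7 3-(trimethylsilyl)prop-2-ynal
Product: 8 (R)-1-(trimethylsilyl)hex-5-en-1-yn-3-ol
Conditions: (+)-Ipc2BOMe (from (−)-α-pinene), allylMgBr, Et2O, −78 °C to rt; then 7, −100 to −78 °C; NaBO3·4H2O, THF/H2O, rt
Reagents that add atoms: allylmagnesium bromide, C=CC[Mg]Br, transferred by way of B-allyldiisopinocampheylborane, C=CCB([C@H]1C[C@H]2C[C@@H]([C@@H]1C)C2(C)C)[C@H]1C[C@H]2C[C@@H]([C@@H]1C)C2(C)C
Why: Brown asymmetric allylboration through a chair Zimmerman–Traxler transition state; the (−)-α-pinene-derived reagent is expected to deliver allyl to the Re face of the ynal and so set the (R)-carbinol (to be confirmed by Mosher ester analysis, the antipodal reagent being equally available), and the perborate work-up spares the C–Si bond.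

Step 4
Reactants: 8 (R)-1-(trimethylsilyl)hex-5-en-1-yn-3-ol
Product: 9 (R)-6-methyl-1-(trimethylsilyl)hept-5-en-1-yn-3-ol
Conditions: Grubbs II (3 mol%), 2-methyl-2-butene (large excess), CH2Cl2, rt to 35 °C
Reagents that add atoms: 2-methyl-2-butene, CC=C(C)C
Why: Olefin cross-metathesis with a large excess of 2-methyl-2-butene should convert the terminal vinyl group into the trisubstituted prenyl-type alkene with loss of propene, the silyl-capped alkyne and the carbinol centre being untouched.

Step 5
Reactants: 9 (R)-6-methyl-1-(trimethylsilyl)hept-5-en-1-yn-3-ol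
Product: 10 (R)-6-methylhept-5-en-1-yn-3-ol
Conditions: K2CO3 (0.2 equiv), MeOH, rt
Reagents that add atoms: none
Why: Base-catalysed methanolysis of the alkynyl C–Si bond (protodesilylation) frees the terminal alkyne without affecting the stereocentre or the alkene.

Step 6
Reactants: 10 (R)-6-methylhept-5-en-1-yn-3-ol; 6 3,6-bis(methoxymethoxy)benzocyclobutene-1,2-dione
Product: 12 8-hydroxy-8-[(3R)-3-hydroxy-6-methylhept-5-en-1-yn-1-yl]-2,5-bis(methoxymethoxy)bicyclo[4.2.0]octa-1,3,5-trien-7-one (both C8 epimers), via dilithium alkynolate 11 (not isolated)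
Conditions: 10, n-BuLi (2.05 equiv), THF, −78 to −20 °C; cannulated into 6 (1.2 equiv), THF, −78 °C; NH4Cl aq at −78 °C
Reagents that add atoms: none
Why: Double deprotonation gives the alkoxide–acetylide 11, whose acetylide carbon should add 1,2 to one of the two equivalent strained ketones of 6 at −78 °C (inverse addition and the α-alkoxide formed stop it at mono-addition); the new tertiary carbinol forms without selectivity, which is irrelevant because step 7 destroys it.

Step 7
Reactants: 12 8-hydroxy-8-[(3R)-3-hydroxy-6-methylhept-5-en-1-yn-1-yl]-2,5-bis(methoxymethoxy)bicyclo[4.2.0]octa-1,3,5-trien-7-one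
Product: 14 (R)-2-(1-hydroxy-4-methylpent-3-en-1-yl)-5,8-bis(methoxymethoxy)naphthalene-1,4-dione, via o-quinoid ketene 13 (not isolated)
Conditions: toluene (0.01 M, degassed), 110 °C
Reagents that add atoms: none
Why: Heating should open the four-membered ring of 12 by conrotatory 4π electrocyclic cleavage of the C(=O)–C(OH) bond, the hydroxyl rotating outward and the alkynyl inward, to give the o-quinoid ketene 13. The ketene carbon then bonds to the distal alkyne carbon in a 6-endo-dig closure that restores the benzene ring and gives a diradical (aryloxyl oxygen and sp2 C3); transfer of the carbinol hydrogen to C3 delivers the quinone without an oxidant. The closest known reaction type is the Moore rearrangement of 4-alkynyl-4-hydroxycyclobutenones and their benzo-fused analogues to 1,4-quinones. The only ring formed is the quinone ring (former ketone carbon, former carbinol carbon, the two ring-fusion carbons and both alkyne carbons), a 4→6 ring expansion. No stereocentre is created: the carbinol centre of 12 is destroyed so both epimers converge, and C1′ is a spectator. The selectivity needed is 6-endo over 5-exo closure (which would give a 2-alkylidene-indane-1,3-dione); it is favoured by the alkyl-type, non-radical-stabilising substituent on the alkyne terminus, high dilution suppresses intermolecular capture of the ketene by hydroxyl groups, and regiochemistry is moot because the two carbonyls of 6 are equivalent.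

Step 8
Reactants: 15 3-hydroxy-3-methylbutanoic acid
Product: 16 3-acetoxy-3-methylbutanoic acid
Conditions: AcCl (neat, excess), 0 °C to rt; evaporate; THF/H2O, rt
Reagents that add atoms: acetyl chloride, CC(=O)Cl
Why: Acetylation of the tertiary alcohol of a hydroxy acid with neat acetyl chloride is a standard route to tertiary acetoxy acids, the transient mixed anhydride being hydrolysed on aqueous work-up.

Step 9
Reactants: 14 (R)-2-(1-hydroxy-4-methylpent-3-en-1-yl)-5,8-bis(methoxymethoxy)naphthalene-1,4-dione; 16 3-acetoxy-3-methylbutanoic acid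
Product: 17 (R)-1-[5,8-bis(methoxymethoxy)-1,4-dioxo-1,4-dihydronaphthalen-2-yl]-4-methylpent-3-en-1-yl 3-acetoxy-3-methylbutanoate
Conditions: DCC (1.5 equiv), DMAP (0.1 equiv), CH2Cl2, 0 °C to rt
Reagents that add atoms: none
Why: Steglich esterification acylates the secondary C1′ hydroxyl at oxygen, hence with retention, with no free phenol to compete; low temperature and catalytic DMAP limit E1cB loss of the β-acetoxy group.

Step 10
Reactants: 17 (R)-1-[5,8-bis(methoxymethoxy)-1,4-dioxo-1,4-dihydronaphthalen-2-yl]-4-methylpent-3-en-1-yl 3-acetoxy-3-methylbutanoate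
Product: 18 (R)-1-(5,8-dihydroxy-1,4-dioxo-1,4-dihydronaphthalen-2-yl)-4-methylpent-3-en-1-yl 3-acetoxy-3-methylbutanoate (β-acetoxyisovalerylshikonin, CNP0153496.1)
Conditions: B-bromocatecholborane (3 equiv), CH2Cl2, −78 °C; NaHCO3 aq
Reagents that add atoms: none
Why: Lewis-acid cleavage of the two aryl methoxymethyl acetals at −78 °C, assisted by the peri quinone carbonyls, should unveil the hydrogen-bonded naphthazarin while the carboxylic esters (including the tertiary acetate) and the trisubstituted alkene are expected to survive.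

**Compound list**

1 | 2-bromobenzene-1,4-diol (bromohydroquinone) | Oc1ccc(O)c(Br)c1 | starting material
2 | 2-bromo-1,4-bis(methoxymethoxy)benzene | COCOc1ccc(OCOC)c(Br)c1 | intermediate
3 | 1,2-diethoxy-1,2-bis(trimethylsilyloxy)ethene (E/Z mixture) | CCOC(O[Si](C)(C)C)=C(OCC)O[Si](C)(C)C | starting material
4 | 3,6-bis(methoxymethoxy)benzyne (not isolated) | COCOC1=CC=C(OCOC)C#C1 | intermediate
5 | 7,8-diethoxy-2,5-bis(methoxymethoxy)-7,8-bis(trimethylsilyloxy)bicyclo[4.2.0]octa-1,3,5-triene (cis/trans mixture, not isolated) | CCOC1(O[Si](C)(C)C)c2c(OCOC)ccc(OCOC)c2C1(OCC)O[Si](C)(C)C | intermediate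
6 | 3,6-bis(methoxymethoxy)benzocyclobutene-1,2-dione (2,5-bis(methoxymethoxy)bicyclo[4.2.0]octa-1,3,5-triene-7,8-dione) | COCOc1ccc(OCOC)c2c1C(=O)C2=O | intermediate
7 | 3-(trimethylsilyl)prop-2-ynal | C[Si](C)(C)C#CC=O | starting material
8 | (R)-1-(trimethylsilyl)hex-5-en-1-yn-3-ol | C[Si](C)(C)C#C[C@H](O)CC=C | intermediate
9 | (R)-6-methyl-1-(trimethylsilyl)hept-5-en-1-yn-3-ol | C[Si](C)(C)C#C[C@H](O)CC=C(C)C | intermediate
10 | (R)-6-methylhept-5-en-1-yn-3-ol | C#C[C@H](O)CC=C(C)C | intermediate
11 | dilithium (R)-6-methylhept-5-en-1-yn-1-id-3-olate (not isolated) | [Li]C#C[C@H](O[Li])CC=C(C)C | intermediate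
12 | 8-hydroxy-8-[(3R)-3-hydroxy-6-methylhept-5-en-1-yn-1-yl]-2,5-bis(methoxymethoxy)bicyclo[4.2.0]octa-1,3,5-trien-7-one (both C8 epimers) | COCOc1ccc(OCOC)c2c1C(=O)C2(O)C#C[C@H](O)CC=C(C)C | intermediate
13 | {6-[(4R)-1,4-dihydroxy-7-methyloct-6-en-2-yn-1-ylidene]-2,5-bis(methoxymethoxy)cyclohexa-2,4-dien-1-ylidene}methanone (o-quinoid ketene, not isolated) | O=C=C1/C(=C(/O)C#C[C@H](O)CC=C(C)C)C(OCOC)=CC=C1OCOC | intermediate
14 | (R)-2-(1-hydroxy-4-methylpent-3-en-1-yl)-5,8-bis(methoxymethoxy)naphthalene-1,4-dione | COCOc1ccc(OCOC)c2c1C(=O)C=C([C@H](O)CC=C(C)C)C2=O | intermediate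
15 | 3-hydroxy-3-methylbutanoic acid | CC(C)(O)CC(=O)O | starting material
16 | 3-acetoxy-3-methylbutanoic acid | CC(=O)OC(C)(C)CC(=O)O | intermediate
17 | (R)-1-[5,8-bis(methoxymethoxy)-1,4-dioxo-1,4-dihydronaphthalen-2-yl]-4-methylpent-3-en-1-yl 3-acetoxy-3-methylbutanoate | CC(=O)OC(C)(C)CC(=O)O[C@H](CC=C(C)C)C1=CC(=O)c2c(OCOC)ccc(OCOC)c2C1=O | intermediate
18 | (R)-1-(5,8-dihydroxy-1,4-dioxo-1,4-dihydronaphthalen-2-yl)-4-methylpent-3-en-1-yl 3-acetoxy-3-methylbutanoate | CC(=O)OC(C)(C)CC(=O)O[C@H](CC=C(C)C)C1=CC(=O)c2c(O)ccc(O)c2C1=O | target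

**Totals.** Total step count: 10. Longest linear sequence: 7 steps (3, 4, 5, 6, 7, 9, 10).

**Steps most likely to fail**

1. Step 7. The ketene may close in the 5-exo mode onto the proximal alkyne carbon, or the aryl radical may abstract hydrogen from the side chain instead of taking the carbinol hydrogen. The fallback replaces the diradical pathway by a closed-shell 6π-electrocyclisation; it sets out from 10 (and 6) and returns at 14. The alcohol of 10 is silylated (TBSCl, imidazole) to (R)-tert-butyl(dimethyl)[(6-methylhept-5-en-1-yn-3-yl)oxy]silane F1. Hydrozirconation with the Schwartz reagent and iodinolysis give (R,E)-tert-butyl[(1-iodo-6-methylhepta-1,5-dien-3-yl)oxy]dimethylsilane F2. Iodine–lithium exchange (t-BuLi, Et2O, −78 °C) and addition to 6 should give the 2-alkenyl-2-hydroxybenzocyclobutenone F3. Heating in toluene should open this to a dienylketene that electrocyclises and tautomerises to the hydroquinone, (R)-2-[1-(tert-butyldimethylsilyloxy)-4-methylpent-3-en-1-yl]-5,8-bis(methoxymethoxy)naphthalene-1,4-diol F4, again by 4→6 ring expansion. Ag2O oxidation gives the silylated quinone F5, and HF·pyridine returns 14.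

2. Step 2. The cycloaddition of the hindered tetra-oxygenated alkene may be too slow, so that the aryne is consumed by amine addition or oligomerisation, or the silyl groups may be lost early. The fallback builds the second carbonyl by oxidation; it sets out from 2 and returns at 6. The aryne is generated with NaNH2 in THF in the presence of 1,1-diethoxyethene to give 7,7-diethoxy-2,5-bis(methoxymethoxy)bicyclo[4.2.0]octa-1,3,5-triene F6. Dilute acid gives 3,6-bis(methoxymethoxy)benzocyclobutenone F7. Radical benzylic dibromination (NBS, 2.2 equiv, initiator) gives the 2,2-dibromo ketone F8, and silver(I)-assisted hydrolysis (AgOCOCF3, aq. MeCN) gives 6.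

3. Step 10. The Lewis acid may ionise or eliminate the tertiary acetate, or HBr may add to the alkene during acetal cleavage. The fallback changes the order of events; it sets out from 14 and returns at 18. The MOM groups are removed at the alcohol stage (B-bromocatecholborane, −78 °C) to give shikonin F9. Steglich esterification of F9 with 16 (DCC, cat. DMAP) then acylates the side-chain hydroxyl, since the phenols are deactivated by hydrogen bonding to the quinone carbonyls, and gives 18 directly.

**Further compounds**

F1 | step 7 | (R)-tert-butyl(dimethyl)[(6-methylhept-5-en-1-yn-3-yl)oxy]silane | C#C[C@H](O[Si](C)(C)C(C)(C)C)CC=C(C)C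
F2 | step 7 | (R,E)-tert-butyl[(1-iodo-6-methylhepta-1,5-dien-3-yl)oxy]dimethylsilane | I/C=C/[C@H](O[Si](C)(C)C(C)(C)C)CC=C(C)C
F3 | step 7 | 8-hydroxy-8-[(1E,3R)-3-(tert-butyldimethylsilyloxy)-6-methylhepta-1,5-dien-1-yl]-2,5-bis(methoxymethoxy)bicyclo[4.2.0]octa-1,3,5-trien-7-one | COCOc1ccc(OCOC)c2c1C(=O)C2(O)/C=C/[C@H](O[Si](C)(C)C(C)(C)C)CC=C(C)C
F4 | step 7 | (R)-2-[1-(tert-butyldimethylsilyloxy)-4-methylpent-3-en-1-yl]-5,8-bis(methoxymethoxy)naphthalene-1,4-diol | COCOc1ccc(OCOC)c2c(O)c([C@H](O[Si](C)(C)C(C)(C)C)CC=C(C)C)cc(O)c12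
F5 | step 7 | (R)-2-[1-(tert-butyldimethylsilyloxy)-4-methylpent-3-en-1-yl]-5,8-bis(methoxymethoxy)naphthalene-1,4-dione | COCOc1ccc(OCOC)c2c1C(=O)C=C([C@H](O[Si](C)(C)C(C)(C)C)CC=C(C)C)C2=O
F6 | step 2 | 7,7-diethoxy-2,5-bis(methoxymethoxy)bicyclo[4.2.0]octa-1,3,5-triene | CCOC1(OCC)Cc2c(OCOC)ccc(OCOC)c12
F7 | step 2 | 2,5-bis(methoxymethoxy)bicyclo[4.2.0]octa-1,3,5-trien-7-one | COCOc1ccc(OCOC)c2c1CC2=O
F8 | step 2 | 8,8-dibromo-2,5-bis(methoxymethoxy)bicyclo[4.2.0]octa-1,3,5-trien-7-one | COCOc1ccc(OCOC)c2c1C(Br)(Br)C2=O
F9 | step 10 | shikonin, (R)-5,8-dihydroxy-2-(1-hydroxy-4-methylpent-3-en-1-yl)naphthalene-1,4-dione | O[C@H](CC=C(C)C)C1=CC(=O)c2c(O)ccc(O)c2C1=O
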